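## The problem

Target 18 is a 2,6-diaryl-3,7-dioxabicyclo[3.3.0]octane. Two tetrahydrofuran rings share the C1–C5 bond: ring A (C1–C2–O3–C4–C5) carries the 3-hydroxy-4,5-dimethoxyphenyl group (aryl A) on C2, and ring B (C5–C6–O7–C8–C1) carries the 3,4,5-trimethoxyphenyl group (aryl B) on C6. The core is C2-symmetric, but the aryl groups differ by one O-methyl group, so a dimerisation is excluded and the two halves must be introduced separately. There are four contiguous stereocentres (1R,2S,5R,6S). The cis ring fusion follows from the bicycle, so the tasks are the absolute configuration and the two trans relationships H1/H2 and H5/H6 that place both aryl groups on the convex face. A benzylic centre set first (C6) can steer the bridgeheads C5 and C1 through a five-membered ring, and the other (C2) can be left to thermodynamic control while it is still enolisable, because exo is the more stable position. The benzylic C2–O3 and C6–O7 bonds lie next to electron-rich arenes: they ionise under protic or Lewis acid (endo epimers, reductive opening) and are cleaved by hydrogenolysis, and the phenol needs a mask that leaves without acid or hydrogen. The feature that opens the key step is that, without O3, the carbons C2–C1–C5–C4 of ring A close to a cyclobutanone fused to ring B. Its C1–C5 bond is the former C=C bond of a γ-aryl butenolide, and its carbonyl carbon C4 lies next to the benzylic carbon C2, which can migrate to oxygen when O3 is put back.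

## Retrosynthesis

**18 ⇐ 17.** Only the O–Si bond of the phenol is cut. A triisopropylsilyl ether is preferred to a benzyl ether (hydrogenolysis would endanger C2–O3 and C6–O7) and to acetal-type groups (acid). It has to survive strong base, light, peracid, hydride and cold BF3·OEt2, and to leave with fluoride.

**17 ⇐ 16 ⇐ 15.** No skeletal bond is cut; C4 and C8 are raised to the carboxyl level. This is preferred to opening both rings to a tetraol and re-closing them, because the C2–O3 and C6–O7 bonds then never have to be made at a benzylic carbon. Dilactone 15 has the full skeleton and all four stereocentres, and its ring A lactone is recognisable as the product of an oxygen insertion. The forward direction asks for two lactones to be reduced to cyclic ethers without ionising the benzylic ethers: i-Bu2AlH to bis-lactol 16, then a silane with a Lewis acid in the cold.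

**15 ⇐ 14.** The C2–O3 bond is cut, O3 is removed and C2 is joined to C4, which gives cyclobutanone 14. The alternative of removing O7 on the other side would place the ketone next to the carbon that already carries the controlling aryl B. In 14 the carbon that must migrate is benzylic, migration proceeds with retention, and C2 is α to the ketone, so its exo configuration can be reached by equilibration. The precursor has one heteroatom less and only carbocyclic strain to build. The forward reaction must let C2 migrate in preference to the ring-fusion carbon C5.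

**14 ⇐ 13.** The ketone is masked as its diethyl ketal, the form in which the four-membered ring is made. Hydrolysis must not open the ring, and the same operation is used to equilibrate C2.

**13 ⇐ 7 + 12.** The C4–C5 and C1–C2 bonds are cut in a retro-[2+2] sense. The other way of splitting the cyclobutanone (C2–C4 and C1–C5, an aryl ketene with a dihydrofuran) offers no regiochemical bias. The chosen cut pairs the electron-poor C1=C5 bond of butenolide 7 with the electron-rich ketene acetal 12 in a head-to-tail sense. Fragment 7 has one stereocentre and 12 has none, so the route becomes convergent. The forward reaction must give head-to-tail regiochemistry and addition anti to aryl B.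

**7 ⇐ 6 ⇐ 4 + 5; 4 ⇐ 3 ⇐ 1 + 2.** The C1=C5 bond is cut by retro-metathesis, the O7–C8 bond by retro-acylation with acryloyl chloride 5, and the C5–C6 bond by retro-Grignard addition of 2 to aldehyde 1. The single stereocentre of 4 comes from an enzymatic resolution of 3, whose sense is predictable. Its price is the loss of half of a two-carbon-extended commodity aldehyde at the second step.

**12 ⇐ 9 + 10; 9 ⇐ 8.** The C2=C4 bond is cut by a Horner–Wittig disconnection to aldehyde 9 and the commercially available phosphine oxide 10. This is two steps from phenol 8 and avoids the cyanide and acidic orthoester chemistry of the classical ketene acetal route, which an aryl silyl ether would not tolerate. The ethyl acetal is chosen because 10 is the available reagent; the ketal is a spectator that is hydrolysed in step 8.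

## Roads not taken

**Alternative 1:** The cuts are C1–C2 and C5–C6 on a butenolide that carries neither aryl group. The lithiated dithiane A2 would add to the β-carbon of the trityl-protected butenolide A1 anti to its side chain, and the enolate would be trapped by aldehyde 1 to give the trans-disubstituted lactone A3.
- Merits: the tandem conjugate addition–aldol is a well-tried three-component coupling, better precedented than the key step chosen here. The trans arrangement across the lactone is exactly the C1/C5 relationship the cis-fused bicycle needs.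
- Weak points: neither ring of the target is formed. The lactone carbonyl becomes C4, and the γ-carbon becomes C8 only after its trityloxymethyl carbon is excised (reduction, detritylation, glycol cleavage, reduction). The dithiane must be removed and the C2 ketone reduced selectively. The C6 carbinol is not controlled in the aldol step. The required sense of induction calls for the (R)-butenolide A1, which belongs to the D-glutamic acid series.
- Comparison: Alternative 1 is the safer key step. Against it the chosen plan sets a ring and both bridgeheads in its key step, fixes C6 beforehand with an enzyme and C2 afterwards by equilibration, and needs five steps after the key step where A3 needs roughly twice as many.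

**Alternative 2:** The cuts are C1–C5 and C6–O7 in an acyclic epoxy cinnamyl ether A4. Cp2TiCl (trivalent titanium) would open the epoxide to the C1 radical, 5-exo cyclisation onto C5=C6 would close ring A, and oxidation of the benzylic C6 centre with iodine would let O7 close ring B, giving A5, which is identical with 17.
- Merits: both rings are made in one flask, no redox adjustment follows, and only desilylation remains. In step count this road is clearly shorter than the chosen one.
- Weak points: C2 is the only stereocentre present and must control three new ones. The C1/C2 trans relationship is plausible, but material that cyclises with C1/C5 trans cannot close ring B, and C6 is set by capture of a benzylic cation, which can give exo/endo mixtures. Titanium is used in excess. A4 itself needs an enantiopure benzylic carbinol (the same effort as 4) and a terminal epoxide made in the presence of an electron-rich cinnamyl alkene.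
- Comparison: Alternative 2 wins on brevity. The chosen plan offers a defined control element for every stereocentre (enzyme for C6, face of the butenolide for C5, ring fusion for C1, equilibration for C2), and pays for it with a photochemical step of uncertain efficiency and three redox steps.

**Alternative 3:** The cut is C6–O7 in the arylidene lactone A6 (ring A lactone, aryl B-methylidene on C5, hydroxymethyl on C1). Acid would generate a C6 cation stabilised by the para-methoxy group, the C8 hydroxyl would capture it, and protonation at C5 would give the cis-fused lactone A7.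
- Merits: A6 is available by aldol condensation with aldehyde 1, C6 is set thermodynamically to exo, and only one lactone has to be reduced afterwards. The endgame is one redox operation shorter than the chosen one and needs no photochemistry.
- Weak points: the para-methoxy group of aryl B is flanked by two methoxy groups that twist it out of conjugation and withdraw inductively, so the cation is less stabilised than in a 4-methoxyphenyl case and stronger acid is needed. The same acid can ionise the benzylic lactone bond C2–O3 next to aryl A, and the closure is reversible. The trans C1/C2 lactone A6 needs its own asymmetric synthesis.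
- Comparison: Alternative 3 is more conventional and shorter at the end. The chosen plan instead sets C6 first and never exposes a benzylic C–O bond to strong acid.

Key step: step 7

Assumption: the atom labels C1–C8, O3 and O7 of the bicyclic core are used for every intermediate, whatever its systematic numbering; photoadduct 13 is written as its exo-aryl A epimer, and any endo epimer formed beside it converges on 14 in step 8.

## Route

Step 1
Reactants: 1 3,4,5-trimethoxybenzaldehyde; 2 vinylmagnesium bromide
Product: 3 rac-1-(3,4,5-trimethoxyphenyl)prop-2-en-1-ol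
Conditions: THF, −20 → 0 °C; aq. NH4Cl
Reagents that add atoms: none
Why: Grignard 1,2-addition to the aryl aldehyde forms the C5–C6 bond; the carbinol is racemic at this stage and is resolved in step 2.

Step 2
Reactants: 3 rac-1-(3,4,5-trimethoxyphenyl)prop-2-en-1-ol
Product: 4 (S)-1-(3,4,5-trimethoxyphenyl)prop-2-en-1-ol
Conditions: Novozym 435 (immobilised lipase B of Candida antarctica), vinyl acetate, t-BuOMe, 30 °C, stopped just past half conversion
Reagents that add atoms: none
Why: Lipase-catalysed kinetic resolution by irreversible transesterification; for a secondary carbinol with a large (aryl) and a medium (vinyl) substituent the enzyme should acetylate the (R)-enantiomer and leave (S)-4, which has the configuration of C6. Running slightly past half conversion should raise the optical purity of the remaining alcohol at the cost of half the material.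

Step 3
Reactants: 4 (S)-1-(3,4,5-trimethoxyphenyl)prop-2-en-1-ol; 5 acryloyl chloride
Product: 6 (S)-1-(3,4,5-trimethoxyphenyl)prop-2-en-1-yl prop-2-enoate
Conditions: Et3N, CH2Cl2, −20 → 0 °C
Reagents that add atoms: none
Why: O-Acylation of the secondary alcohol with an acid chloride forms O7–C8; the C6–O7 bond is not touched, so the configuration is kept, and base at low temperature avoids ionisation of the electron-rich allylic ester.

Step 4
Reactants: 6 (S)-1-(3,4,5-trimethoxyphenyl)prop-2-en-1-yl prop-2-enoate
Product: 7 (S)-5-(3,4,5-trimethoxyphenyl)furan-2(5H)-one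
Conditions: second-generation Grubbs catalyst RuCl2(=CHPh)(PCy3)(H2IMes) (5 mol%), CH2Cl2 (0.01 M), reflux
Reagents that add atoms: none
Why: Ring-closing olefin metathesis of an allyl acrylate to a butenolide, a standard use of this catalyst with electron-poor alkenes; it forms C1=C5 with loss of ethene, high dilution suppresses cross-metathesis, and C6 is not involved.

Step 5
Reactants: 8 3-hydroxy-4,5-dimethoxybenzaldehyde
Product: 9 3,4-dimethoxy-5-(triisopropylsilyloxy)benzaldehyde
Conditions: i-Pr3SiCl, imidazole, DMF, rt
Reagents that add atoms: chlorotriisopropylsilane, CC(C)[Si](Cl)(C(C)C)C(C)C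
Why: Silylation of the phenol; the bulky silyl ether should tolerate the bases of step 6, peracid, hydride and cold BF3·OEt2 and is removed by fluoride at the end.

Step 6
Reactants: 9 3,4-dimethoxy-5-(triisopropylsilyloxy)benzaldehyde; 10 (diethoxymethyl)diphenylphosphine oxide
Product: 12 1-(2,2-diethoxyethenyl)-3,4-dimethoxy-5-(triisopropylsilyloxy)benzene, via lithium alkoxide adduct 11 (not isolated)
Conditions: 10, LiN(i-Pr)2, THF, −100 °C; 9, −100 → −78 °C; KOt-Bu, −78 °C → rt; filtration through basic alumina
Reagents that add atoms: none
Why: Horner–Wittig olefination: lithiated 10 adds to aldehyde 9 and, after exchange of lithium for potassium, alkoxide 11 loses diphenylphosphinate by syn elimination to give the ketene O,O-acetal (C2=C4). The two ethoxy groups are identical, so no alkene geometry has to be controlled; 12 is acid-sensitive and is used at once.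

Step 7
Reactants: 7 (S)-5-(3,4,5-trimethoxyphenyl)furan-2(5H)-one; 12 1-(2,2-diethoxyethenyl)-3,4-dimethoxy-5-(triisopropylsilyloxy)benzene
Product: 13 (1R,4S,5S,7S)-6,6-diethoxy-7-[3,4-dimethoxy-5-(triisopropylsilyloxy)phenyl]-4-(3,4,5-trimethoxyphenyl)-3-oxabicyclo[3.2.0]heptan-2-one
Conditions: fac-Ir(dFppy)3 (1 mol%), 12 (2.5 equiv), degassed MeCN (0.3 M in 7), 427 nm LEDs, 0 °C
Reagents that add atoms: none
Why: Proposed new method: the sensitiser (dFppy = 2-(2,4-difluorophenyl)pyridinato; triplet energy about 60 kcal/mol, a weak excited-state oxidant and not a carbonyl compound) should pass its energy only to the styrene-type ketene acetal 12, the lowest triplet in the mixture, whose nucleophilic dialkoxy-substituted terminus C4 then adds to the electron-poor β-carbon C5 of ground-state 7; the resulting triplet 1,4-diradical, benzylic at C2 and α to the lactone carbonyl at C1, crosses to the singlet and couples C1 with C2. The closest known reaction types are the [2+2] photocycloaddition of furan-2(5H)-ones with 1,1-dialkoxyethenes (same head-to-tail bond set, furanone as the excited partner) and the visible-light triplet-sensitised [2+2] cycloaddition of styrenes with alkenes; should energy reach 7 instead, its β-carbon would attack the acetal carbon of 12 and give the same diradical. The cyclobutane is the only ring closed, by a stepwise [2+2] process: intermolecular C4–C5 bond formation followed by recombination of the 1,4-diradical (C1–C2). C5 is set by attack anti to aryl B on the neighbouring stereocentre C6, which shields one face of the flat butenolide; C1 follows from C5 because a four-membered ring can only be fused cis to the lactone; C2 is set in the diradical collapse, where the exo position of aryl A is favoured but not secured, and is corrected in step 8; the acetal carbon C4 is not stereogenic. The step needs head-to-tail regiochemistry, anti facial selectivity and cross- over homo-coupling: the first should follow from the polarity match and the stability of the diradical, the second from the C6 aryl group, the third from a high concentration of 7 and an excess of 12, whose unproductive triplet decay merely regenerates 12 because twisting about its C=C bond interconverts identical structures.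

Step 8
Reactants: 13 (1R,4S,5S,7S)-6,6-diethoxy-7-[3,4-dimethoxy-5-(triisopropylsilyloxy)phenyl]-4-(3,4,5-trimethoxyphenyl)-3-oxabicyclo[3.2.0]heptan-2-one
Product: 14 (1R,4S,5S,7S)-7-[3,4-dimethoxy-5-(triisopropylsilyloxy)phenyl]-4-(3,4,5-trimethoxyphenyl)-3-oxabicyclo[3.2.0]heptane-2,6-dione
Conditions: 1 M aq. HCl, THF, rt; then DBU (0.1 equiv), CH2Cl2, 0 °C → rt
Reagents that add atoms: water, O
Why: Acid-catalysed acetal hydrolysis through the oxocarbenium ion at C4 gives the cyclobutanone; C2, now benzylic and α to the ketone, is then equilibrated through its enolate to the exo position (aryl A trans to the lactone ring), which corrects whatever epimer ratio step 7 delivers. A catalytic amidine base in the cold is chosen because enolisation towards C5 could expel the C6 carboxylate.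

Step 9
Reactants: 14 (1R,4S,5S,7S)-7-[3,4-dimethoxy-5-(triisopropylsilyloxy)phenyl]-4-(3,4,5-trimethoxyphenyl)-3-oxabicyclo[3.2.0]heptane-2,6-dione
Product: 15 (1S,2S,5S,6S)-2-[3,4-dimethoxy-5-(triisopropylsilyloxy)phenyl]-6-(3,4,5-trimethoxyphenyl)-3,7-dioxabicyclo[3.3.0]octane-4,8-dione
Conditions: mCPBA, CH2Cl2, 0 °C → rt
Reagents that add atoms: 3-chloroperoxybenzoic acid, OOC(=O)c1cccc(Cl)c1
Why: Baeyer–Villiger oxidation: the peracid adds to the strained ketone and in the Criegee intermediate the benzylic carbon C2 migrates to oxygen with retention, which inserts O3 between C2 and C4. C2 should migrate in preference to C5, which is deactivated by the acyloxy-bearing C6 next to it; relief of ring strain should make the reaction fast at a temperature where the arenes are not attacked.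

Step 10
Reactants: 15 (1S,2S,5S,6S)-2-[3,4-dimethoxy-5-(triisopropylsilyloxy)phenyl]-6-(3,4,5-trimethoxyphenyl)-3,7-dioxabicyclo[3.3.0]octane-4,8-dione
Product: 16 (1S,2S,5S,6S)-2-[3,4-dimethoxy-5-(triisopropylsilyloxy)phenyl]-6-(3,4,5-trimethoxyphenyl)-3,7-dioxabicyclo[3.3.0]octane-4,8-diol (bis-lactol, anomers at C4 and C8)
Conditions: i-Bu2AlH (2.3 equiv), CH2Cl2, −78 °C; aq. potassium sodium tartrate
Reagents that add atoms: none
Why: Partial reduction of both lactones to lactols with a dialkylaluminium hydride; the tetrahedral aluminium acetals persist at −78 °C and collapse only on work-up, so no diol should form. No stereocentre of the core is touched and the anomeric mixture is of no consequence.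

Step 11
Reactants: 16 (1S,2S,5S,6S)-2-[3,4-dimethoxy-5-(triisopropylsilyloxy)phenyl]-6-(3,4,5-trimethoxyphenyl)-3,7-dioxabicyclo[3.3.0]octane-4,8-diol
Product: 17 (1R,2S,5R,6S)-2-[3,4-dimethoxy-5-(triisopropylsilyloxy)phenyl]-6-(3,4,5-trimethoxyphenyl)-3,7-dioxabicyclo[3.3.0]octane
Conditions: Et3SiH, BF3·OEt2, CH2Cl2, −78 → −40 °C
Reagents that add atoms: none
Why: Ionic hydrogenation of lactols: BF3·OEt2 generates the oxocarbenium ions at C4 and C8, which the silane reduces to the methylene groups of rings A and B. Neither carbon becomes a stereocentre, and the low temperature is meant to keep the benzylic C2–O3 and C6–O7 bonds from ionising.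

Step 12
Reactants: 17 (1R,2S,5R,6S)-2-[3,4-dimethoxy-5-(triisopropylsilyloxy)phenyl]-6-(3,4,5-trimethoxyphenyl)-3,7-dioxabicyclo[3.3.0]octane
Product: 18 5-[(1R,2S,5R,6S)-6-(3,4,5-trimethoxyphenyl)-3,7-dioxabicyclo[3.3.0]octan-2-yl]-2,3-dimethoxyphenol
Conditions: Bu4NF, AcOH, THF, 0 °C
Reagents that add atoms: none
Why: Fluoride-induced cleavage of the aryl silyl ether, buffered with acetic acid so that the phenoxide is protonated as it forms; the benzylic ethers and all stereocentres are inert to these conditions.

## Compound list

1 | 3,4,5-trimethoxybenzaldehyde | COc1cc(C=O)cc(OC)c1OC | starting material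
2 | vinylmagnesium bromide | C=C[Mg]Br | starting material
3 | rac-1-(3,4,5-trimethoxyphenyl)prop-2-en-1-ol | C=CC(O)c1cc(OC)c(OC)c(OC)c1 | intermediate
4 | (S)-1-(3,4,5-trimethoxyphenyl)prop-2-en-1-ol | C=C[C@H](O)c1cc(OC)c(OC)c(OC)c1 | intermediate
5 | acryloyl chloride | C=CC(=O)Cl | starting material
6 | (S)-1-(3,4,5-trimethoxyphenyl)prop-2-en-1-yl prop-2-enoate | C=CC(=O)O[C@@H](C=C)c1cc(OC)c(OC)c(OC)c1 | intermediate
7 | (S)-5-(3,4,5-trimethoxyphenyl)furan-2(5H)-one | O=C1C=C[C@H](O1)c1cc(OC)c(OC)c(OC)c1 | intermediate
8 | 3-hydroxy-4,5-dimethoxybenzaldehyde | COc1cc(C=O)cc(O)c1OC | starting material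
9 | 3,4-dimethoxy-5-(triisopropylsilyloxy)benzaldehyde | COc1cc(C=O)cc(O[Si](C(C)C)(C(C)C)C(C)C)c1OC | intermediate
10 | (diethoxymethyl)diphenylphosphine oxide | CCOC(OCC)P(=O)(c1ccccc1)c1ccccc1 | starting material
11 | lithium 2,2-diethoxy-1-[3,4-dimethoxy-5-(triisopropylsilyloxy)phenyl]-2-(diphenylphosphoryl)ethan-1-olate (racemic, not isolated) | [Li+].CCOC(OCC)(C([O-])c1cc(OC)c(OC)c(O[Si](C(C)C)(C(C)C)C(C)C)c1)P(=O)(c1ccccc1)c1ccccc1 | intermediate
12 | 1-(2,2-diethoxyethenyl)-3,4-dimethoxy-5-(triisopropylsilyloxy)benzene | CCOC(OCC)=Cc1cc(OC)c(OC)c(O[Si](C(C)C)(C(C)C)C(C)C)c1 | intermediate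
13 | (1R,4S,5S,7S)-6,6-diethoxy-7-[3,4-dimethoxy-5-(triisopropylsilyloxy)phenyl]-4-(3,4,5-trimethoxyphenyl)-3-oxabicyclo[3.2.0]heptan-2-one (systematic locants 1, 4, 5, 6, 7 are core C1, C6, C5, C4, C2) | O=C1O[C@H](c2cc(OC)c(OC)c(OC)c2)[C@@H]2[C@H]1[C@@H](c1cc(OC)c(OC)c(O[Si](C(C)C)(C(C)C)C(C)C)c1)C2(OCC)OCC | intermediate
14 | (1R,4S,5S,7S)-7-[3,4-dimethoxy-5-(triisopropylsilyloxy)phenyl]-4-(3,4,5-trimethoxyphenyl)-3-oxabicyclo[3.2.0]heptane-2,6-dione | O=C1O[C@H](c2cc(OC)c(OC)c(OC)c2)[C@@H]2[C@H]1[C@@H](c1cc(OC)c(OC)c(O[Si](C(C)C)(C(C)C)C(C)C)c1)C2=O | intermediate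
15 | (1S,2S,5S,6S)-2-[3,4-dimethoxy-5-(triisopropylsilyloxy)phenyl]-6-(3,4,5-trimethoxyphenyl)-3,7-dioxabicyclo[3.3.0]octane-4,8-dione (core numbering) | O=C1O[C@H](c2cc(OC)c(OC)c(OC)c2)[C@@H]2[C@H]1[C@@H](c1cc(OC)c(OC)c(O[Si](C(C)C)(C(C)C)C(C)C)c1)OC2=O | intermediate
16 | (1S,2S,5S,6S)-2-[3,4-dimethoxy-5-(triisopropylsilyloxy)phenyl]-6-(3,4,5-trimethoxyphenyl)-3,7-dioxabicyclo[3.3.0]octane-4,8-diol (anomeric mixture at C4 and C8) | OC1O[C@H](c2cc(OC)c(OC)c(OC)c2)[C@@H]2[C@H]1[C@@H](c1cc(OC)c(OC)c(O[Si](C(C)C)(C(C)C)C(C)C)c1)OC2O | intermediate
17 | (1R,2S,5R,6S)-2-[3,4-dimethoxy-5-(triisopropylsilyloxy)phenyl]-6-(3,4,5-trimethoxyphenyl)-3,7-dioxabicyclo[3.3.0]octane | COc1cc([C@H]2OC[C@H]3[C@@H]2CO[C@@H]3c2cc(OC)c(OC)c(OC)c2)cc(O[Si](C(C)C)(C(C)C)C(C)C)c1OC | intermediate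
18 | 5-[(1R,2S,5R,6S)-6-(3,4,5-trimethoxyphenyl)-3,7-dioxabicyclo[3.3.0]octan-2-yl]-2,3-dimethoxyphenol | COc1cc([C@H]2OC[C@H]3[C@@H]2CO[C@@H]3c2cc(OC)c(OC)c(OC)c2)cc(O)c1OC | target

## Step count and least certain steps

Total: 12 steps. Longest linear sequence: 10 steps (steps 1–4 and 7–12, from 1); the ketene acetal branch (steps 5 and 6) is two steps.

**Step 7 (key step, proposed new method).** The most likely failure is that the triplet of 12 decays by twisting, couples with itself or transfers an electron to the excited sensitiser faster than it adds to 7, so that cross-addition stays slow while 12 is consumed. Incomplete anti selectivity would also erode the purity at C5 and C1.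

Fallback, using known chemistry and introducing aryl A after the photocycloaddition instead of during it:
- It sets out from 7, which is irradiated with an excess of commercially available 1,1-diethoxyethene under the ultraviolet conditions established for γ-substituted furan-2(5H)-ones. This known head-to-tail, anti-selective cycloaddition should give the aryl-free ketal 6,6-diethoxy-4-(3,4,5-trimethoxyphenyl)-3-oxabicyclo[3.2.0]heptan-2-one F1.
- Dilute acid would hydrolyse it to the cyclobutanone 4-(3,4,5-trimethoxyphenyl)-3-oxabicyclo[3.2.0]heptane-2,6-dione F2.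
- Me3SiOTf/Et3N would convert F2 into the enol silane 6-(trimethylsilyloxy)-4-(3,4,5-trimethoxyphenyl)-3-oxabicyclo[3.2.0]hept-6-en-2-one F3. Enolisation should go only towards C2, because a double bond to the ring-fusion carbon C5 would be highly strained.
- Palladium-catalysed α-arylation of F3 (Pd2(dba)3 as source of zerovalent palladium, P(t-Bu)3, Bu3SnF) with the aryl bromide (5-bromo-2,3-dimethoxyphenoxy)triisopropylsilane F4, made by silylation of 5-bromo-2,3-dimethoxyphenol, followed by the base equilibration of step 8, comes back to the route at 14.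

**Step 9.** The most likely failure is migration of the ring-fusion carbon C5 in competition with C2, which would insert oxygen on the wrong side of C4.

Fallback, in which radical stability instead of migratory aptitude decides the regiochemistry:
- It sets out from 14, which is irradiated in methanol at about 300 nm. Norrish type 1 cleavage on the benzylic side, ring expansion to the oxacarbene and O–H insertion should give the ring A methyl acetal 4-methoxy-2-[3,4-dimethoxy-5-(triisopropylsilyloxy)phenyl]-6-(3,4,5-trimethoxyphenyl)-3,7-dioxabicyclo[3.3.0]octan-8-one F5.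
- i-Bu2AlH would reduce the remaining lactone to the lactol 4-methoxy-2-[3,4-dimethoxy-5-(triisopropylsilyloxy)phenyl]-6-(3,4,5-trimethoxyphenyl)-3,7-dioxabicyclo[3.3.0]octan-8-ol F6.
- Et3SiH/BF3·OEt2 would reduce acetal and lactol together, coming back to the route at 17.

**Step 8.** The most likely failure is β-elimination of the C6 carboxylate after enolisation towards C5 under base, or incomplete equilibration at C2.

Fallback, which moves the stereocorrection from enolate chemistry to ionisation of a benzylic lactone:
- It sets out from 13, which is hydrolysed with acid alone. This would give 14 together with its C2 epimer, the endo-aryl A ketone (1R,4S,5S,7R)-7-[3,4-dimethoxy-5-(triisopropylsilyloxy)phenyl]-4-(3,4,5-trimethoxyphenyl)-3-oxabicyclo[3.2.0]heptane-2,6-dione F7.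
- Baeyer–Villiger oxidation of the mixture would give 15 and the endo-aryl A dilactone (1S,2R,5S,6S)-2-[3,4-dimethoxy-5-(triisopropylsilyloxy)phenyl]-6-(3,4,5-trimethoxyphenyl)-3,7-dioxabicyclo[3.3.0]octane-4,8-dione F8.
- Brief exposure to CF3CO2H in CH2Cl2 should ionise the benzylic C2–O3 bond of F8 (carboxylate as leaving group) and re-close it to the more stable exo lactone, coming back to the route at 15.

**Step 11.** The most likely failure is ionisation of the benzylic C2–O3 or C6–O7 bond by BF3·OEt2, followed by epimerisation or hydride capture with ring opening.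

Fallback without Lewis acid:
- It sets out from 15, which LiBH4 in THF would reduce to the tetraol (1S,2R,3R,4S)-1-[3,4-dimethoxy-5-(triisopropylsilyloxy)phenyl]-2,3-bis(hydroxymethyl)-4-(3,4,5-trimethoxyphenyl)butane-1,4-diol F9.
- MeSO2Cl in pyridine would sulfonylate the two primary hydroxyls, and each benzylic hydroxyl would displace the sulfonate on the distal carbon (O3 onto C4, O7 onto C8) with retention at C2 and C6, coming back to the route at 17.

## Further compounds

F1 | step 7 | (1R,4S,5S)-6,6-diethoxy-4-(3,4,5-trimethoxyphenyl)-3-oxabicyclo[3.2.0]heptan-2-one | O=C1O[C@H](c2cc(OC)c(OC)c(OC)c2)[C@@H]2[C@H]1CC2(OCC)OCC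
F2 | step 7 | (1R,4S,5S)-4-(3,4,5-trimethoxyphenyl)-3-oxabicyclo[3.2.0]heptane-2,6-dione | O=C1O[C@H](c2cc(OC)c(OC)c(OC)c2)[C@@H]2[C@H]1CC2=O
F3 | step 7 | 6-(trimethylsilyloxy)-4-(3,4,5-trimethoxyphenyl)-3-oxabicyclo[3.2.0]hept-6-en-2-one (cis-fused, configuration as in F2) | O=C1O[C@H](c2cc(OC)c(OC)c(OC)c2)[C@@H]2[C@H]1C=C2O[Si](C)(C)C
F4 | step 7 | (5-bromo-2,3-dimethoxyphenoxy)triisopropylsilane | COc1cc(Br)cc(O[Si](C(C)C)(C(C)C)C(C)C)c1OC
F5 | step 9 | 4-methoxy-2-[3,4-dimethoxy-5-(triisopropylsilyloxy)phenyl]-6-(3,4,5-trimethoxyphenyl)-3,7-dioxabicyclo[3.3.0]octan-8-one (C1, C2, C5, C6 as in 15; C4 anomers) | O=C1O[C@H](c2cc(OC)c(OC)c(OC)c2)[C@@H]2[C@H]1[C@@H](c1cc(OC)c(OC)c(O[Si](C(C)C)(C(C)C)C(C)C)c1)OC2OC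
F6 | step 9 | 4-methoxy-2-[3,4-dimethoxy-5-(triisopropylsilyloxy)phenyl]-6-(3,4,5-trimethoxyphenyl)-3,7-dioxabicyclo[3.3.0]octan-8-ol (C4 and C8 anomers) | OC1O[C@H](c2cc(OC)c(OC)c(OC)c2)[C@@H]2[C@H]1[C@@H](c1cc(OC)c(OC)c(O[Si](C(C)C)(C(C)C)C(C)C)c1)OC2OC
F7 | step 8 | (1R,4S,5S,7R)-7-[3,4-dimethoxy-5-(triisopropylsilyloxy)phenyl]-4-(3,4,5-trimethoxyphenyl)-3-oxabicyclo[3.2.0]heptane-2,6-dione (C2 epimer of 14) | O=C1O[C@H](c2cc(OC)c(OC)c(OC)c2)[C@@H]2[C@H]1[C@H](c1cc(OC)c(OC)c(O[Si](C(C)C)(C(C)C)C(C)C)c1)C2=O
F8 | step 8 | (1S,2R,5S,6S)-2-[3,4-dimethoxy-5-(triisopropylsilyloxy)phenyl]-6-(3,4,5-trimethoxyphenyl)-3,7-dioxabicyclo[3.3.0]octane-4,8-dione (C2 epimer of 15) | O=C1O[C@H](c2cc(OC)c(OC)c(OC)c2)[C@@H]2[C@H]1[C@H](c1cc(OC)c(OC)c(O[Si](C(C)C)(C(C)C)C(C)C)c1)OC2=O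
F9 | step 11 | (1S,2R,3R,4S)-1-[3,4-dimethoxy-5-(triisopropylsilyloxy)phenyl]-2,3-bis(hydroxymethyl)-4-(3,4,5-trimethoxyphenyl)butane-1,4-diol | OC[C@H]([C@H](O)c1cc(OC)c(OC)c(O[Si](C(C)C)(C(C)C)C(C)C)c1)[C@H](CO)[C@H](O)c1cc(OC)c(OC)c(OC)c1
A1 | alternative 1 | (R)-5-(trityloxymethyl)furan-2(5H)-one | O=C1O[C@@H](COC(c2ccccc2)(c2ccccc2)c2ccccc2)C=C1
A2 | alternative 1 | 2-[3,4-dimethoxy-5-(triisopropylsilyloxy)phenyl]-1,3-dithiane | COc1cc(C2SCCCS2)cc(O[Si](C(C)C)(C(C)C)C(C)C)c1OC
A3 | alternative 1 | trans-α,β-disubstituted lactone from dithiane addition and aldol trapping (C6 carbinol as one epimer) | O=C1O[C@@H](COC(c2ccccc2)(c2ccccc2)c2ccccc2)[C@H](C2(SCCCS2)c2cc(OC)c(OC)c(O[Si](C(C)C)(C(C)C)C(C)C)c2)[C@H]1[C@H](O)c1cc(OC)c(OC)c(OC)c1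
A4 | alternative 2 | epoxy cinnamyl ether, 2-{(R)-[3,4-dimethoxy-5-(triisopropylsilyloxy)phenyl][(E)-3-(3,4,5-trimethoxyphenyl)prop-2-enyloxy]methyl}oxirane (epoxide carbon unassigned) | COc1cc(cc(O[Si](C(C)C)(C(C)C)C(C)C)c1OC)[C@@H](OC/C=C/c1cc(OC)c(OC)c(OC)c1)C1CO1
A5 | alternative 2 | O-triisopropylsilyl ether of the target (identical with 17) | COc1cc(cc(O[Si](C(C)C)(C(C)C)C(C)C)c1OC)[C@H]1OC[C@H]2[C@@H]1CO[C@@H]2c1cc(OC)c(OC)c(OC)c1
A6 | alternative 3 | (E)-α-(3,4,5-trimethoxybenzylidene) lactone of ring A with hydroxymethyl on C1 | COc1cc(cc(O[Si](C(C)C)(C(C)C)C(C)C)c1OC)[C@H]1OC(=O)/C(=C/c2cc(OC)c(OC)c(OC)c2)[C@@H]1CO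
A7 | alternative 3 | silyl-protected 2,6-diaryl-3,7-dioxabicyclo[3.3.0]octan-4-one | COc1cc(cc(O[Si](C(C)C)(C(C)C)C(C)C)c1OC)[C@H]1OC(=O)[C@H]2[C@@H]1CO[C@@H]2c1cc(OC)c(OC)c(OC)c1
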